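1. The pitfall is that a reading of target counts all its forms, whereas the question asks for free target. So the readings below speak of total target, and free target is some part of it.

| flask | starting material | coupling partner | second substrate | remark | time |
|---|---|---|---|---|---|
| cedar | 0.050 M | 0.032 M | 0.25 M | run made earlier |  |
| elm | 0.050 M | 0.078 M | 0.25 M | run made earlier |  |
| maple | 0.050 M | 0.14 M | 0.25 M | run made earlier |  |
| delta | 0.050 M | 0.0400 M | 0.250 M |  | 3.0 min |
| zeta | 0.050 M | 0.0600 M | 0.250 M |  | 3.0 min |
| beta | 0.050 M | 0.100 M | 0.250 M |  | 3.0 min |
| theta | 0.050 M | 0.150 M | 0.250 M |  | 3.0 min |

- cedar (time / min: target / %, starting material / %): 0.250: 6.9, 93.3; 0.417: 9.1, 91.4; 0.833: 13.4, 86.9; 1.50: 17.3, 83.7; 3.00: 20.0, 79.8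
- elm (time / min: target / %, starting material / %): 0.667: 26.6, 72.8; 1.33: 38.3, 62.6; 2.00: 43.9, 56.7; 2.50: 47.0, 53.9; 3.00: 47.8, 50.9
- maple (time / min: target / %, starting material / %): 0.250: 26.6, 74.5; 0.417: 36.1, 63.9; 0.833: 50.3, 50.5; 1.50: 62.6, 37.3; 3.00: 76.2, 24.8

(scatter of a reading: 0.5 percentage points)

1. [target] (only what is free in solution) at the end for delta, zeta, beta, theta, in this order
2. the course of these numbers from the first flask to the last (hardly changes / falls all the way / rises all the way / rises, then falls / falls, then rises)

- a reading or a percentage of target counts all its forms, free or not
- the concentration of target that is asked is that of its free form alone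
- "hardly changes" means that all values lie within two and a half points (for a concentration: within two and a half percent of the largest)

2. I read a partner price from the runs: the coupling partner charged per target formed, all forms counted, late in a run that has slowed. Cedar gives 3.20 at 3.00 min, and elm gives 3.26 at 3.00 min.

3. I hold two amounts against each other. One is the charge c(coupling partner). The other is the demand, the price times c(starting material), here 0.160 M. Their ratio is the share of starting material I expect as target.

4. In delta the charge of 0.0400 M is less than the demand, so I treat coupling partner as the limiting reagent. I expect 25.0 % as target in delta, a total of 0.0125 M. Maple warns me about time: its ratio is 87.5 %, but its reading at 3.00 min is lower, 76.2 %. So I expect theta to fall short of its ratio too. The readings do not split total from free, so I commit to no free value.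

5. The forecast gives free target as 0.0127 M, 0.0187 M, 0.0295 M and 0.0395 M, a course that rises all the way. It holds that “any binding of target to partner should be small”. Here we differ: my delta figure is a total, and its figure is a free concentration.

6. The flasks give free target as 0.00155 M, 0.00164 M, 0.00147 M and 0.00109 M, so the row rises, then falls. In delta at 3.00 min, idle adduct stands at 22.3 % of the starting material charged, and target with all its forms at 25.4 %.

    coupling partner + target ⇌ idle adduct, settled at all times (K = 1000 /M)
    starting material + coupling partner ⇌ target (K = 8.10 /M, k = 0.190 /M/s)
    second substrate + coupling partner ⇌ second product (K = 4.60 /M, k = 0.0900 /M/s)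

The price in delta comes to 3.14. In zeta the ratio of charge to demand gives 37.5 %, and at 3.00 min zeta holds, all forms counted, target at 38.0 % of the starting material charged.

The data come from a simulation with made-up constants, and the scatter is random.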